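**Assumptions.** The target is drawn as the free bis(hydrogen sulfate); it is made and handled as the disodium salt, and the drawn acid is its protonated form. Locants: West decalin C1–C10 (C4 carries the linker, C5=C6, C9 carries the arylmethyl); East decalin C1'–C10' (C1'=C10', C4' gem-dimethyl, C9' carries the linker). Target configuration: West 4S,8R,9R,10S; East 5'R,8'S,9'R. ArCH2 = 2,5-dimethoxybenzyl. W = (1S,4aS,5R,6R)-5-(ArCH2)-1,5,6-trimethyl-1,2,3,4,4a,5,6,7-octahydronaphthalen-1-yl (the West decalin, attached through C4).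

## Retrosynthetic overview

1. Target ⇐ hydroquinone ⇐ 2,5-dimethoxyaryl ether (CAN, dithionite, then SO3·pyridine); the arene is carried from step 2.
2. East ring A' (C1'=C10') is closed last by intramolecular McMurry coupling; its C4' arm comes from acetone aldol and Sakurai allylation on the ring-B' ketone.
3. The halves are joined at C9'–CH2: the enolate from Cu-catalysed asymmetric methyl addition to 2-methylcyclohexenone (sets C8', then C9') is alkylated by a West iodide.
4. West C4 and the C5=C6 alkene come from an Eschenmoser–Claisen rearrangement of a 6α-allylic alcohol, itself made by ketoreductase reduction of a bicyclic enone (ring A by cuprate addition and aldol condensation).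
5. West ring B comes from cyclohexenone: Cu-catalysed asymmetric methyl addition (C8), benzylation/methylation (C9), Wharton transposition. Ring order: B → A, then B' → A'.

## Route

**Step 1**
Reactants: 1, cyclohex-2-en-1-one
Product: 2, (R)-trimethyl[(3-methylcyclohex-1-en-1-yl)oxy]silane
Conditions: Me2Zn, Cu(OTf)2 (2 mol%), BINOL-derived phosphoramidite (4 mol%, antipode chosen to give 3R), PhMe, −30 °C; then TMSOTf
Reagents that add atoms: dimethylzinc, C[Zn]C; TMSOTf, C[Si](C)(C)OS(=O)(=O)C(F)(F)F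
Why: Cu-catalysed asymmetric conjugate addition sets C8 (first stereocentre) under catalyst control, and O-silylation fixes the enolate regiochemistry.

**Step 2**
Reactants: 2; 3, 2-(bromomethyl)-1,4-dimethoxybenzene
Product: 4, (2S,3R)-2-(ArCH2)-3-methylcyclohexan-1-one
Conditions: MeLi, THF, 0 °C; then 3, DMPU, −78 → −20 °C
Reagents that add atoms: none (both reactants listed)
Why: regiospecific lithium enolate alkylation (SN2) anti to the methyl group; the C2 configuration is erased in step 4.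

**Step 3**
Reactants: 4
Product: 5, (5R,6S)-6-(ArCH2)-5-methylcyclohex-2-en-1-one
Conditions: LDA, THF, −78 °C, TMSCl; then Pd(OAc)2, MeCN, rt
Reagents that add atoms: none
Why: Saegusa–Ito oxidation; kinetic deprotonation occurs at the CH2 rather than the tertiary α-carbon.

**Step 4**
Reactants: 5
Product: 6, (5R,6R)-6-(ArCH2)-5,6-dimethylcyclohex-2-en-1-one
Conditions: LDA, THF, −78 °C; MeI, DMPU, −78 → 0 °C
Reagents that add atoms: iodomethane, CI
Why: α'-alkylation of the kinetic cross-conjugated enolate; MeI enters anti to the pseudoaxial C5 methyl, so C9 carries ArCH2 cis to the C8 methyl.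

**Step 5**
Reactants: 6
Product: 7, (3R,4R)-3-(ArCH2)-3,4-dimethyl-7-oxabicyclo[4.1.0]heptan-2-one (epoxide diastereomers, both used)
Conditions: 30% H2O2, NaOH (cat.), MeOH, 0 °C
Reagents that add atoms: hydrogen peroxide, OO
Why: Weitz–Scheffer nucleophilic epoxidation; the ketone has no other enolisable position and the epoxide configuration is lost later.

**Step 6**
Reactants: 7
Product: 8, (4R,5R)-4-(ArCH2)-4,5-dimethylcyclohex-2-en-1-ol (carbinol epimers)
Conditions: N2H4·H2O, AcOH (cat.), MeOH, 0 °C → rt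
Reagents that add atoms: none (hydrazine supplies only H; N2 is lost)
Why: Wharton transposition moves the oxygen from C10 to C6 and the alkene to C5=C10.

**Step 7**
Reactants: 8
Product: 9, (4R,5R)-4-(ArCH2)-4,5-dimethylcyclohex-2-en-1-one
Conditions: MnO2, CH2Cl2, rt
Reagents that add atoms: none
Why: allylic alcohol oxidation.

**Step 8**
Reactants: 9; 10, 2-(3-chloropropyl)-2-methyl-1,3-dioxolane
Product: 11, (3R,4R,5R)-4-(ArCH2)-4,5-dimethyl-3-[3-(2-methyl-1,3-dioxolan-2-yl)propyl]cyclohexan-1-one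
Conditions: 10, Mg, THF; CuBr·SMe2 (0.3 equiv), TMSCl, −78 → −40 °C; then K2CO3, MeOH
Reagents that add atoms: none (both reactants listed)
Why: TMSCl-accelerated cuprate conjugate addition; axial attack trans to the C8 methyl (3,5-trans rule) and anti to the axial ArCH2 sets C10 with H cis to ArCH2.

**Step 9**
Reactants: 11
Product: 12, (3R,4R,4aS)-4-(ArCH2)-3,4,8-trimethyl-3,4,4a,5,6,7-hexahydronaphthalen-1(2H)-one
Conditions: 2 M HCl, THF, rt; then NaOMe, MeOH, reflux
Reagents that add atoms: none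
Why: ketal hydrolysis then intramolecular aldol condensation; only the fused six-membered mode can dehydrate to a conjugated enone, and C8/C9/C10 are not enolisable.

**Step 10**
Reactants: 12
Product: 13, (1S,3R,4R,4aS)-4-(ArCH2)-3,4,8-trimethyl-1,2,3,4,4a,5,6,7-octahydronaphthalen-1-ol (6α-OH)
Conditions: ketoreductase (NADPH-dependent KRED, Prelog-selective, picked from a panel), NADP+ (cat.), glucose, glucose dehydrogenase, phosphate buffer pH 7, 15% DMSO, 30 °C
Reagents that add atoms: none (hydride only)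
Why: enzyme-controlled carbonyl reduction delivers hydride to the β-face, giving the axial (S)-allylic alcohol whose configuration is relayed to C4 in step 11.

**Step 11**
Reactants: 13
Product: 14, 2-(W)-N,N-dimethylacetamide
Conditions: MeC(OMe)2NMe2 (5 equiv), xylenes, 140 °C
Reagents that add atoms: N,N-dimethylacetamide dimethyl acetal, CC(OC)(OC)N(C)C
Why: Eschenmoser–Claisen [3,3] rearrangement; suprafacial transfer from the 6α C–O bond builds the C4 quaternary centre (CH2 α, Me β) and places the alkene at C5=C6.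

**Step 12**
Reactants: 14
Product: 15, 2-(W)ethan-1-ol
Conditions: LiH2N·BH3 (from LDA and BH3·NH3), THF, 0 °C → rt
Reagents that add atoms: none
Why: lithium amidotrihydroborate reduction of a tertiary amide to the primary alcohol.

**Step 13**
Reactants: 15
Product: 16, W–CH2CH2–I
Conditions: I2, PPh3, imidazole, CH2Cl2, 0 °C → rt
Reagents that add atoms: iodine, II
Why: Appel iodination of an unhindered primary alcohol.

**Step 14**
Reactants: 17, 2-methylcyclohex-2-en-1-one
Product: 18, (S)-[(2,3-dimethylcyclohex-1-en-1-yl)oxy]trimethylsilane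
Conditions: Me3Al, CuTC (5 mol%), chiral phosphinamine (SimplePhos-type) ligand (10 mol%, antipode chosen to give 3S), Et2O, −30 °C; then TMSOTf
Reagents that add atoms: trimethylaluminium, C[Al](C)C; TMSOTf, C[Si](C)(C)OS(=O)(=O)C(F)(F)F
Why: Cu-catalysed asymmetric conjugate addition to the α-substituted enone sets C8' (first East stereocentre), and silylation stores the tetrasubstituted enolate.

**Step 15**
Reactants: 18 (3 equiv); 16
Product: 19, (2R,3S)-2,3-dimethyl-2-[2-(W)ethyl]cyclohexan-1-one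
Conditions: 18, MeLi, THF, 0 °C → rt; then 16, HMPA, −40 °C → rt
Reagents that add atoms: none (both reactants listed)
Why: regiospecific enolate alkylation (SN2) anti to the pseudoaxial C8' methyl creates the C9' quaternary centre with the linker trans to that methyl.

**Step 16**
Reactants: 19
Product: 20, (2R,3S)-6-(2-hydroxypropan-2-yl)-2,3-dimethyl-2-[2-(W)ethyl]cyclohexan-1-one (C6 epimers)
Conditions: LDA, THF, −78 °C; ZnCl2; acetone; AcOH quench at −78 °C
Reagents that add atoms: acetone, CC(C)=O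
Why: directed aldol addition at C5', the only enolisable position.

**Step 17**
Reactants: 20
Product: 21, (2R,3S)-2,3-dimethyl-6-(propan-2-ylidene)-2-[2-(W)ethyl]cyclohexan-1-one
Conditions: MsCl, Et3N, DMAP, CH2Cl2, 0 °C → rt; then DBU, rt
Reagents that add atoms: none
Why: E1cB dehydration gives the conjugated isopropylidene ketone.

**Step 18**
Reactants: 21
Product: 22, (2R,3S,6R)-2,3-dimethyl-6-(2-methylpent-4-en-2-yl)-2-[2-(W)ethyl]cyclohexan-1-one
Conditions: allyltrimethylsilane, TiCl4, 2,6-di-tert-butylpyridine, CH2Cl2, −78 °C; then NaOMe, MeOH, 50 °C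
Reagents that add atoms: allyltrimethylsilane, C=CC[Si](C)(C)C
Why: Hosomi–Sakurai conjugate allylation builds C4'; base equilibration puts the bulky group equatorial, giving H5' cis to the axial C9' methyl.

**Step 19**
Reactants: 22
Product: 23, (2R,3S,6R)-6-(5-hydroxy-2-methylpentan-2-yl)-2,3-dimethyl-2-[2-(W)ethyl]cyclohexan-1-one
Conditions: 9-BBN, THF, 0 °C → rt; then H2O2, pH 7 buffer
Reagents that add atoms: hydrogen peroxide, OO (9-BBN adds H)
Why: anti-Markovnikov hydroboration–oxidation of the only monosubstituted alkene; the trisubstituted alkene and hindered ketone are inert to 9-BBN.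

**Step 20**
Reactants: 23
Product: 24, 4-methyl-4-{(1R,3R,4S)-3,4-dimethyl-2-oxo-3-[2-(W)ethyl]cyclohexyl}pentanal
Conditions: Dess–Martin periodinane, NaHCO3, CH2Cl2, rt
Reagents that add atoms: none
Why: Dess–Martin oxidation to the 1,6-keto-aldehyde.

**Step 21**
Reactants: 24
Product: 25, dimethyl ether of the target's hydroquinone (full C30 bis-decalin with 2,5-dimethoxybenzyl on C9)
Conditions: TiCl3(DME)1.5, Zn–Cu, DME, reflux, slow addition (high dilution)
Reagents that add atoms: none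
Why: intramolecular McMurry coupling of ketone C10' with aldehyde C1' closes ring A' and places the alkene regiospecifically at C1'=C10'.

**Step 22**
Reactants: 25
Product: 26, the corresponding 2-substituted 1,4-benzoquinone
Conditions: (NH4)2Ce(NO3)6, MeCN/H2O (3:1), 0 °C, 15 min
Reagents that add atoms: water, O (quinone oxygens)
Why: CAN oxidative demethylation of the 1,4-dimethoxyarene; trisubstituted alkenes tolerate brief exposure at 0 °C.

**Step 23**
Reactants: 26
Product: 27, the hydroquinone (desulfated target)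
Conditions: Na2S2O4, EtOAc/H2O, rt, degassed
Reagents that add atoms: none
Why: dithionite reduction of the quinone; used immediately to avoid re-oxidation.

**Step 24**
Reactants: 27
Product: 28, target
Conditions: SO3·pyridine (10 equiv), pyridine, 50 °C, Ar; NaHCO3 work-up (disodium salt); H+ resin, 0 °C for the acid form
Reagents that add atoms: sulfur trioxide–pyridine, O=S(=O)=O.c1ccncc1
Why: O-sulfation of both phenols with SO3·pyridine; there is no other nucleophilic site.

## Compound list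

1 | cyclohex-2-en-1-one | O=C1C=CCCC1 | starting material
2 | (R)-trimethyl[(3-methylcyclohex-1-en-1-yl)oxy]silane | C[C@@H]1CCCC(O[Si](C)(C)C)=C1 | intermediate
3 | 2-(bromomethyl)-1,4-dimethoxybenzene | COc1ccc(OC)c(CBr)c1 | starting material
4 | (2S,3R)-2-(2,5-dimethoxybenzyl)-3-methylcyclohexan-1-one | C[C@@H]1CCCC(=O)[C@H]1Cc1cc(OC)ccc1OC | intermediate
5 | (5R,6S)-6-(2,5-dimethoxybenzyl)-5-methylcyclohex-2-en-1-one | C[C@@H]1CC=CC(=O)[C@H]1Cc1cc(OC)ccc1OC | intermediate
6 | (5R,6R)-6-(2,5-dimethoxybenzyl)-5,6-dimethylcyclohex-2-en-1-one | C[C@@H]1CC=CC(=O)[C@]1(C)Cc1cc(OC)ccc1OC | intermediate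
7 | (3R,4R)-3-(2,5-dimethoxybenzyl)-3,4-dimethyl-7-oxabicyclo[4.1.0]heptan-2-one | C[C@@H]1CC2OC2C(=O)[C@]1(C)Cc1cc(OC)ccc1OC | intermediate
8 | (4R,5R)-4-(2,5-dimethoxybenzyl)-4,5-dimethylcyclohex-2-en-1-ol | C[C@@H]1CC(O)C=C[C@]1(C)Cc1cc(OC)ccc1OC | intermediate
9 | (4R,5R)-4-(2,5-dimethoxybenzyl)-4,5-dimethylcyclohex-2-en-1-one | C[C@@H]1CC(=O)C=C[C@]1(C)Cc1cc(OC)ccc1OC | intermediate
10 | 2-(3-chloropropyl)-2-methyl-1,3-dioxolane | CC1(CCCCl)OCCO1 | starting material
11 | (3R,4R,5R)-4-(2,5-dimethoxybenzyl)-4,5-dimethyl-3-[3-(2-methyl-1,3-dioxolan-2-yl)propyl]cyclohexan-1-one | C[C@@H]1CC(=O)C[C@@H](CCCC2(C)OCCO2)[C@]1(C)Cc1cc(OC)ccc1OC | intermediate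
12 | (3R,4R,4aS)-4-(2,5-dimethoxybenzyl)-3,4,8-trimethyl-3,4,4a,5,6,7-hexahydronaphthalen-1(2H)-one | C[C@@H]1CC(=O)C2=C(C)CCC[C@H]2[C@]1(C)Cc1cc(OC)ccc1OC | intermediate
13 | (1S,3R,4R,4aS)-4-(2,5-dimethoxybenzyl)-3,4,8-trimethyl-1,2,3,4,4a,5,6,7-octahydronaphthalen-1-ol | C[C@@H]1C[C@H](O)C2=C(C)CCC[C@H]2[C@]1(C)Cc1cc(OC)ccc1OC | intermediate
14 | 2-[(1S,4aS,5R,6R)-5-(2,5-dimethoxybenzyl)-1,5,6-trimethyl-1,2,3,4,4a,5,6,7-octahydronaphthalen-1-yl]-N,N-dimethylacetamide | C[C@@H]1CC=C2[C@@H](CCC[C@@]2(C)CC(=O)N(C)C)[C@]1(C)Cc1cc(OC)ccc1OC | intermediate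
15 | 2-[(1S,4aS,5R,6R)-5-(2,5-dimethoxybenzyl)-1,5,6-trimethyl-1,2,3,4,4a,5,6,7-octahydronaphthalen-1-yl]ethan-1-ol | C[C@@H]1CC=C2[C@@H](CCC[C@@]2(C)CCO)[C@]1(C)Cc1cc(OC)ccc1OC | intermediate
16 | (1S,4aS,5R,6R)-5-(2,5-dimethoxybenzyl)-1-(2-iodoethyl)-1,5,6-trimethyl-1,2,3,4,4a,5,6,7-octahydronaphthalene | C[C@@H]1CC=C2[C@@H](CCC[C@@]2(C)CCI)[C@]1(C)Cc1cc(OC)ccc1OC | intermediate
17 | 2-methylcyclohex-2-en-1-one | CC1=CCCCC1=O | starting material
18 | (S)-[(2,3-dimethylcyclohex-1-en-1-yl)oxy]trimethylsilane | C[C@H]1CCCC(O[Si](C)(C)C)=C1C | intermediate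
19 | (2R,3S)-2,3-dimethyl-2-[2-(W)ethyl]cyclohexan-1-one | C[C@@H]1CC=C2[C@@H](CCC[C@@]2(C)CC[C@@]2(C)C(=O)CCC[C@@H]2C)[C@]1(C)Cc1cc(OC)ccc1OC | intermediate
20 | (2R,3S)-6-(2-hydroxypropan-2-yl)-2,3-dimethyl-2-[2-(W)ethyl]cyclohexan-1-one | C[C@@H]1CC=C2[C@@H](CCC[C@@]2(C)CC[C@@]2(C)C(=O)C(C(C)(C)O)CC[C@@H]2C)[C@]1(C)Cc1cc(OC)ccc1OC | intermediate
21 | (2R,3S)-2,3-dimethyl-6-(propan-2-ylidene)-2-[2-(W)ethyl]cyclohexan-1-one | C[C@@H]1CC=C2[C@@H](CCC[C@@]2(C)CC[C@@]2(C)C(=O)C(=C(C)C)CC[C@@H]2C)[C@]1(C)Cc1cc(OC)ccc1OC | intermediate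
22 | (2R,3S,6R)-2,3-dimethyl-6-(2-methylpent-4-en-2-yl)-2-[2-(W)ethyl]cyclohexan-1-one | C[C@@H]1CC=C2[C@@H](CCC[C@@]2(C)CC[C@@]2(C)C(=O)[C@@H](C(C)(C)CC=C)CC[C@@H]2C)[C@]1(C)Cc1cc(OC)ccc1OC | intermediate
23 | (2R,3S,6R)-6-(5-hydroxy-2-methylpentan-2-yl)-2,3-dimethyl-2-[2-(W)ethyl]cyclohexan-1-one | C[C@@H]1CC=C2[C@@H](CCC[C@@]2(C)CC[C@@]2(C)C(=O)[C@@H](C(C)(C)CCCO)CC[C@@H]2C)[C@]1(C)Cc1cc(OC)ccc1OC | intermediate
24 | 4-methyl-4-{(1R,3R,4S)-3,4-dimethyl-2-oxo-3-[2-(W)ethyl]cyclohexyl}pentanal | C[C@@H]1CC=C2[C@@H](CCC[C@@]2(C)CC[C@@]2(C)C(=O)[C@@H](C(C)(C)CCC=O)CC[C@@H]2C)[C@]1(C)Cc1cc(OC)ccc1OC | intermediate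
25 | dimethyl ether of the target's hydroquinone (West 4S,8R,9R,10S; East 5'R,8'S,9'R) | C[C@@H]1CC=C2[C@@H](CCC[C@@]2(C)CC[C@@]2(C)C3=CCCC(C)(C)[C@H]3CC[C@@H]2C)[C@]1(C)Cc1cc(OC)ccc1OC | intermediate
26 | corresponding 2-substituted 1,4-benzoquinone | C[C@@H]1CC=C2[C@@H](CCC[C@@]2(C)CC[C@@]2(C)C3=CCCC(C)(C)[C@H]3CC[C@@H]2C)[C@]1(C)CC1=CC(=O)C=CC1=O | intermediate
27 | corresponding hydroquinone (desulfated target) | C[C@@H]1CC=C2[C@@H](CCC[C@@]2(C)CC[C@@]2(C)C3=CCCC(C)(C)[C@H]3CC[C@@H]2C)[C@]1(C)Cc1cc(O)ccc1O | intermediate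
28 | target | C[C@@H]1CC=C2[C@@H](CCC[C@@]2(C)CC[C@@]2(C)C3=CCCC(C)(C)[C@H]3CC[C@@H]2C)[C@]1(C)Cc1cc(OS(=O)(=O)O)ccc1OS(=O)(=O)O | target

## Summary

Total steps: 24. Longest linear sequence: 23 (steps 1–13, then 15–24); step 14 is the only off-line step.

Steps most likely to fail, each with a fallback that changes the approach:

- **Step 21 (McMurry closure at the doubly hindered C10' ketone).** Fallback: convert alcohol 23 to the iodide, close the ring by SmI2/HMPA intramolecular Barbier addition to the cis-fused tertiary alcohol, then anti-eliminate (SOCl2/pyridine). With OH cis to H5', only C1' offers an anti-periplanar hydrogen.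
- **Step 15 (fragment-joining enolate alkylation with a complex primary iodide).** Fallback: join the halves at the other quaternary centre. Trap the step-14 enolate with allyl iodide, finish the East decalin alone, convert the allyl group to a CH2CH2CO2H arm, esterify it with allylic alcohol 13 and run an Ireland–Claisen rearrangement (forms C4 and C5=C6 during the union). Then remove the carboxyl by Barton decarboxylation with PhSeH as a fast H-donor to suppress 1,2-vinyl shift.
- **Step 10 (enzyme acceptance of the bulky bicyclic enone).** Fallback: substrate-controlled reduction with L-Selectride; equatorial attack anti to the axial C8 methyl gives the same axial 6α-alcohol. If selectivity is poor, use CBS reduction under catalyst control.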